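**Retrosynthetic overview**

1. Target 16 is a 2-methoxy-6-alkyl-1,4-benzoquinone. Ring numbering used here: C1 carries the (CH2)14CO2H chain, C2–H, C3=O, C4–H, C5–OMe, C6=O. The last operation is acidolysis of a tert-butyl ester.
2. The quinone is the oxidised form of a 4-methoxyphenol, which is taken apart in one stroke by a Dötz benzannulation. Bonds C2–C3, C5–C6 and C6–C1 are cut, leaving three components: the carbene ligand of (CO)5Cr=C(OMe)CH=CHOMe (C3, C4, C5), one CO ligand (C6) and the terminal alkyne HC≡C(CH2)14CO2tBu (C1, C2).
3. Enabling feature: the 1,4-dioxygenated six-membered carbocycle, in which the C6 carbonyl lies between the alkyl-bearing C1 and the methoxy-bearing C5, while the C3 carbonyl lies between two ring CH groups (C2, C4). A terminal alkyne (chain next to the CO-derived carbon) and a β-methoxyvinyl methoxycarbene deliver exactly this pattern, and the carbene-derived C3–OMe is unmasked to C3=O by oxidation.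
4. Alkyne 4 comes from 15-bromopentadecanoic acid and lithium acetylide. Carbene complex 11 comes from ethynyltrimethylsilane, Cr(CO)6, Me3OBF4 and methanol.
5. Ring order: the only ring, the quinone carbocycle, is formed in step 5 from three acyclic components.

Key step: step 5

Remark: the target has no stereocentre and no stereogenic double bond, so no stereocontrol is needed; the side chain is read as fourteen methylene groups plus the carboxyl carbon.

**Route**

Step 1
Reactants: 1 15-bromopentadecanoic acid; 2 lithium acetylide ethylenediamine complex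
Product: 3 heptadec-16-ynoic acid
Conditions: 2 (3.5 equiv), DMSO, 10 °C to rt; then 1 M HCl
Reagents that add atoms: none
Why: SN2 alkylation of acetylide by the primary bromide, after in-flask formation of the unreactive lithium carboxylate, should give the terminal alkyne, which as its acetylide is the thermodynamic sink and should not migrate along the chain.

Step 2
Reactants: 3 heptadec-16-ynoic acid
Product: 4 tert-butyl heptadec-16-ynoate
Conditions: Cl3CC(=NH)OtBu, BF3·OEt2 (cat.), CH2Cl2/cyclohexane, rt
Reagents that add atoms: tert-butyl 2,2,2-trichloroacetimidate, CC(C)(C)OC(=N)C(Cl)(Cl)Cl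
Why: Acid-catalysed esterification with a trichloroacetimidate (tert-butyl cation transfer) should mask the acid as an ester that survives the chromium chemistry and the oxidation and can be removed at the end by anhydrous acid, which the base-sensitive methoxyquinone tolerates.

Step 3
Reactants: 5 ethynyltrimethylsilane; 6 hexacarbonylchromium Cr(CO)6
Product: 9 pentacarbonyl[1-methoxy-3-(trimethylsilyl)prop-2-yn-1-ylidene]chromium, via lithium (trimethylsilyl)acetylide 7 (not isolated), via lithium acylchromate 8 (not isolated)
Conditions: n-BuLi, THF, −78 °C; Cr(CO)6, −78 °C to rt; then Me3OBF4, CH2Cl2, −20 °C to 0 °C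
Reagents that add atoms: trimethyloxonium tetrafluoroborate, C[O+](C)C.F[B-](F)(F)F
Why: Fischer carbene synthesis: acetylide 7 should add to a CO ligand of Cr(CO)6 to give acylchromate 8, whose hard oxygen is then methylated by the oxonium salt.

Step 4
Reactants: 9 pentacarbonyl[1-methoxy-3-(trimethylsilyl)prop-2-yn-1-ylidene]chromium
Product: 11 pentacarbonyl[(2E)-1,3-dimethoxyprop-2-en-1-ylidene]chromium, via ethynylcarbene complex 10 (not isolated)
Conditions: MeOH, NaOMe (5 mol %), THF, −20 °C to 0 °C
Reagents that add atoms: methanol, CO
Why: Methoxide should cleave the C(sp)–Si bond, and the resulting ethynylcarbene complex 10, a very strong Michael acceptor, should take up methanol at its terminal carbon (conjugate addition of an alcohol to an alkynylcarbene complex); the push–pull E alkene is the expected thermodynamic product, and exchange at the carbene carbon is degenerate because both alkoxy groups are methoxy.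

Step 5
Reactants: 11 pentacarbonyl[(2E)-1,3-dimethoxyprop-2-en-1-ylidene]chromium (1.3 equiv); 4 tert-butyl heptadec-16-ynoate
Product: 15 tert-butyl 15-(5-methoxy-3,6-dioxocyclohexa-1,4-dien-1-yl)pentadecanoate, via dienylketene chromium complex 12 (not isolated), via arene chromium tricarbonyl complex 13 (not isolated), via free phenol 14 (not isolated)
Conditions: THF (0.05 M), 60 °C, Ar; then (NH4)2Ce(NO3)6, MeCN/H2O, 0 °C
Reagents that add atoms: water, O
Why: Thermal loss of one CO from 11 should let the terminal alkyne insert into the Cr=C bond with its unsubstituted carbon on the carbene carbon; a CO ligand then inserts to give the chromium-bound dienylketene 12, and 6π-electrocyclisation of 12 onto the methoxy-bearing vinyl terminus followed by tautomerisation should deliver the phenol as its Cr(CO)3 complex 13. The closest known reaction is the Dötz benzannulation of alkenyl(alkoxy)carbene chromium complexes with terminal alkynes, worked up in the usual way by oxidation with (NH4)2Ce(NO3)6. The single ring closes by a thermally allowed disrotatory 6π-electrocyclisation of the ketene carbon onto the cis-disposed alkene carbon, after the two intermolecular bonds (C2–C3 and C1–C6) have been made at chromium; no stereocentre is formed, and the alkene geometry of 11 is irrelevant because that carbon becomes aromatic. Three selectivities are needed: the regiochemistry of alkyne insertion, secured by the steric difference between H and the long chain of a terminal alkyne (chain ortho to the new hydroxyl); CO insertion in preference to direct five-membered ring closure, favoured by an alkenyl rather than aryl carbene, by the only moderately donating β-methoxy group, by THF and by low concentration; and para- over ortho-quinone formation, expected because the methoxy group para to the phenol is the one lost as methanol while the ortho methoxy group remains as the vinylogous ester. The oxidant should first remove chromium from 13 as trivalent chromium and then convert the free 4-methoxyphenol 14 into the quinone, with water supplying the new C3 carbonyl oxygen.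

Step 6
Reactants: 15 tert-butyl 15-(5-methoxy-3,6-dioxocyclohexa-1,4-dien-1-yl)pentadecanoate
Product: 16 15-(5-methoxy-3,6-dioxocyclohexa-1,4-dien-1-yl)pentadecanoic acid
Conditions: CF3CO2H/CH2Cl2 (1:3), rt
Reagents that add atoms: none
Why: Acidolysis of the tert-butyl ester (loss of the tert-butyl cation as 2-methylpropene) should free the acid under anhydrous acidic conditions that leave the quinone and its vinylogous methyl ester untouched.

**Compound list**

1 | 15-bromopentadecanoic acid | BrCCCCCCCCCCCCCCC(=O)O | starting material
2 | lithium acetylide ethylenediamine complex | [Li+].[C-]#C.NCCN | starting material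
3 | heptadec-16-ynoic acid | C#CCCCCCCCCCCCCCCC(=O)O | intermediate
4 | tert-butyl heptadec-16-ynoate | C#CCCCCCCCCCCCCCCC(=O)OC(C)(C)C | intermediate
5 | ethynyltrimethylsilane | C#C[Si](C)(C)C | starting material
6 | hexacarbonylchromium Cr(CO)6 | [Cr].[C-]#[O+].[C-]#[O+].[C-]#[O+].[C-]#[O+].[C-]#[O+].[C-]#[O+] | starting material
7 | lithium (trimethylsilyl)acetylide | [Li+].[C-]#C[Si](C)(C)C | intermediate
8 | lithium pentacarbonyl[1-oxido-3-(trimethylsilyl)prop-2-yn-1-ylidene]chromate (lithium acylchromate) | [Li+].[O-]C(=[Cr])C#C[Si](C)(C)C.[C-]#[O+].[C-]#[O+].[C-]#[O+].[C-]#[O+].[C-]#[O+] | intermediate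
9 | pentacarbonyl[1-methoxy-3-(trimethylsilyl)prop-2-yn-1-ylidene]chromium | COC(=[Cr])C#C[Si](C)(C)C.[C-]#[O+].[C-]#[O+].[C-]#[O+].[C-]#[O+].[C-]#[O+] | intermediate
10 | pentacarbonyl(1-methoxyprop-2-yn-1-ylidene)chromium (ethynylcarbene complex) | COC(=[Cr])C#C.[C-]#[O+].[C-]#[O+].[C-]#[O+].[C-]#[O+].[C-]#[O+] | intermediate
11 | pentacarbonyl[(2E)-1,3-dimethoxyprop-2-en-1-ylidene]chromium | CO/C=C/C(OC)=[Cr].[C-]#[O+].[C-]#[O+].[C-]#[O+].[C-]#[O+].[C-]#[O+] | intermediate
12 | chromium tricarbonyl complex of the dienylketene tert-butyl (17E,19E)-18,20-dimethoxy-16-(oxomethylidene)icosa-17,19-dienoate | O=C=C(CCCCCCCCCCCCCCC(=O)OC(C)(C)C)/C=C(OC)\C=C\OC.[Cr].[C-]#[O+].[C-]#[O+].[C-]#[O+] | intermediate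
13 | tricarbonyl{η6-[tert-butyl 15-(2-hydroxy-3,5-dimethoxyphenyl)pentadecanoate]}chromium | COc1cc(OC)c(O)c(CCCCCCCCCCCCCCC(=O)OC(C)(C)C)c1.[Cr].[C-]#[O+].[C-]#[O+].[C-]#[O+] | intermediate
14 | tert-butyl 15-(2-hydroxy-3,5-dimethoxyphenyl)pentadecanoate | COc1cc(OC)c(O)c(CCCCCCCCCCCCCCC(=O)OC(C)(C)C)c1 | intermediate
15 | tert-butyl 15-(5-methoxy-3,6-dioxocyclohexa-1,4-dien-1-yl)pentadecanoate | COC1=CC(=O)C=C(CCCCCCCCCCCCCCC(=O)OC(C)(C)C)C1=O | intermediate
16 | 15-(5-methoxy-3,6-dioxocyclohexa-1,4-dien-1-yl)pentadecanoic acid | COC1=CC(=O)C=C(CCCCCCCCCCCCCCC(=O)O)C1=O | target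

**Step count and risks**

Total step count: 6. Longest linear sequence: 4 steps (1, 2, 5, 6 or 3, 4, 5, 6).

Steps most likely to fail:

Step 5. After alkyne insertion, the chromium vinylcarbene may close to a five-membered ring without taking up CO, or may take up a second alkyne, because the donating β-methoxy group slows CO loss and CO insertion. In the oxidative work-up, loss of the ortho instead of the para methoxy group would also divert material. The fallback builds the ring substitution pattern on a preformed arene. It sets out from 1 and comes back at 15. Compound 1 is esterified with tert-butyl 2,2,2-trichloroacetimidate and BF3·OEt2 to tert-butyl 15-bromopentadecanoate F1. Zinc dust with LiCl in THF should insert into the C–Br bond to give [15-(tert-butoxy)-15-oxopentadecyl]zinc bromide F2. Negishi coupling of F2 with commercial 3-bromo-5-methoxyphenol (Pd(OAc)2, 2-dicyclohexylphosphino-2',6'-dimethoxybiphenyl, THF, slow addition) should give tert-butyl 15-(3-hydroxy-5-methoxyphenyl)pentadecanoate F3. Teuber oxidation of F3 with potassium nitrosodisulfonate (KSO3)2NO in phosphate-buffered aqueous acetone should place the new carbonyl para to the hydroxyl, between the methoxy- and alkyl-bearing carbons, which is 15.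

Step 4. Methoxide may attack the carbene carbon and trigger decomposition instead of conjugate addition, and protodesilylation may be incomplete, giving mixtures. The fallback assembles the β-methoxyvinyl carbene from an acyl chloride instead of an alkynylcarbene. It sets out from 6 and comes back at 11. Cr(CO)6 is reduced with sodium naphthalenide NaC10H8 in THF at −78 °C to disodium pentacarbonylchromate Na2Cr(CO)5 F4. F4 is acylated with (E)-3-methoxyacryloyl chloride F5, made from commercial (E)-3-methoxyacrylic acid and oxalyl chloride, to give sodium pentacarbonyl[(2E)-3-methoxy-1-oxidoprop-2-en-1-ylidene]chromate F6. O-Methylation of F6 with Me3OBF4 in CH2Cl2 should then give 11 directly.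

Step 3. O-Methylation of the delocalised alkynyl acylchromate may be inefficient, with the sensitive alkynylcarbene complex decomposing during alkylation. The fallback makes the C–OMe bond by substitution at the carbene carbon instead of O-alkylation. It sets out from 8 and comes back at 9. The acylate is precipitated with Me4NBr from water as tetramethylammonium pentacarbonyl[1-oxido-3-(trimethylsilyl)prop-2-yn-1-ylidene]chromate F7. F7 is O-acylated with acetyl bromide in CH2Cl2 at −40 °C to pentacarbonyl[1-acetoxy-3-(trimethylsilyl)prop-2-yn-1-ylidene]chromium F8. Treating F8 with methanol at −40 °C should exchange acetoxy for methoxy by addition–elimination and give 9.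

**Further compounds**

F1 | step 5 | tert-butyl 15-bromopentadecanoate | BrCCCCCCCCCCCCCCC(=O)OC(C)(C)C
F2 | step 5 | [15-(tert-butoxy)-15-oxopentadecyl]zinc bromide | Br[Zn]CCCCCCCCCCCCCCC(=O)OC(C)(C)C
F3 | step 5 | tert-butyl 15-(3-hydroxy-5-methoxyphenyl)pentadecanoate | COc1cc(O)cc(CCCCCCCCCCCCCCC(=O)OC(C)(C)C)c1
F4 | step 4 | disodium pentacarbonylchromate Na2Cr(CO)5 | [Na+].[Na+].[Cr-2].[C-]#[O+].[C-]#[O+].[C-]#[O+].[C-]#[O+].[C-]#[O+]
F5 | step 4 | (E)-3-methoxyacryloyl chloride | CO/C=C/C(Cl)=O
F6 | step 4 | sodium pentacarbonyl[(2E)-3-methoxy-1-oxidoprop-2-en-1-ylidene]chromate | [Na+].[O-]C(/C=C/OC)=[Cr].[C-]#[O+].[C-]#[O+].[C-]#[O+].[C-]#[O+].[C-]#[O+]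
F7 | step 3 | tetramethylammonium pentacarbonyl[1-oxido-3-(trimethylsilyl)prop-2-yn-1-ylidene]chromate | C[N+](C)(C)C.[O-]C(=[Cr])C#C[Si](C)(C)C.[C-]#[O+].[C-]#[O+].[C-]#[O+].[C-]#[O+].[C-]#[O+]
F8 | step 3 | pentacarbonyl[1-acetoxy-3-(trimethylsilyl)prop-2-yn-1-ylidene]chromium | CC(=O)OC(=[Cr])C#C[Si](C)(C)C.[C-]#[O+].[C-]#[O+].[C-]#[O+].[C-]#[O+].[C-]#[O+]
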